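The time of reading, 2.5 min, is one of two times held against each other here; the other has to be reckoned from the earlier runs.

the same everywhere: electrophile 0.050 M
- noon: free base 0.10 M; solid nucleophile 0.028 M; scavenger 0.060 M; run made earlier
- summer: free base 0.10 M; solid nucleophile 0.037 M; scavenger 0.060 M; run made earlier
- dawn: free base 0.10 M; solid nucleophile 0.055 M; scavenger 0.068 M; run made earlier
- Saturday's: free base 0.100 M; solid nucleophile 0.0400 M; scavenger 0.0400 M; time 2.5 min
- Sunday's: free base 0.100 M; solid nucleophile 0.0550 M; scavenger 0.0600 M; time 2.5 min

| run | time / min | target / % | electrophile / % |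
|---|---|---|---|
| noon | 0.200 | 0 | 100.2 |
| noon | 0.500 | 0.3 | 99.0 |
| noon | 1.00 | 3.0 | 96.9 |
| noon | 2.50 | 11.6 | 87.1 |
| summer | 0.333 | 0.4 | 100.4 |
| summer | 0.833 | 3.2 | 98.4 |
| summer | 1.50 | 6.3 | 93.6 |
| summer | 2.50 | 14.1 | 86.1 |
| dawn | 0.667 | 0.3 | 98.6 |
| dawn | 1.33 | 4.4 | 94.3 |
| dawn | 2.00 | 9.4 | 89.5 |
| dawn | 2.50 | 14.9 | 87.2 |

(readings scatter by 1 percentage point)

- for acid set free the idle adduct is counted in
- as a solid, counted per litre of solution: solid nucleophile
- candidate steps: electrophile + nucleophile -> acid set free + target; nucleophile + acid set free <-> protonated nucleophile; acid set free + free base <-> salt of the base; solid nucleophile <-> nucleophile; nucleophile + acid set free <-> idle adduct; acid set free + scavenger -> scavenged by-product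
- at the start none of the solid nucleophile is in solution

* which one finishes higher in amount of target, in percent of the electrophile charged ("neither" within 2 percentage points) (Saturday's / Sunday's / neither)
* amount of target at the end, in percent of the electrophile charged, Saturday's
* amount of target at the end, in percent of the electrophile charged, Sunday's

Between 1.33 min and 2.50 min the dawn run's target climbs from 4.4% to 14.9%, so target formation draws 0.00449 M min⁻¹ of nucleophile. At that rate Saturday's flask has 8.91 min as its reach, the solid charge divided by the rate of target formation. Sunday's reach is 12.3 min, and the noon run's, on a lower charge than Saturday's, is 6.24 min, still longer than the time of reading. The reach counts what target formation takes and not the nucleophile standing in solution, so it is an estimate. The reading falls inside it, and with solid expected to be left, target at that time is expected to be zero order in the solid charge.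

The last readings then count as repeats of one flask: 11.6%, 14.1% and 14.9%, with mean 13.5% and standard error 0.58 percentage points. Two judgements stand in this: the noon reading, 3.3 points below the dawn one, is taken as scatter, and Saturday's scavenger charge lies below those of the runs. This reckoning gives 13.5% for both flasks, hence neither. The forecast gives 16% for Saturday's and 17.5% for Sunday's, also neither, noting that “the Saturday extrapolation is uncertain”; both figures stand above the mean.

The flasks give 13.5% for Saturday's and 13.6% for Sunday's, so neither.

    electrophile + nucleophile → acid set free + target (k = 0.182 L mol⁻¹ s⁻¹)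
    nucleophile + acid set free ⇌ protonated nucleophile, settled at all times (K = 6780 L mol⁻¹)
    acid set free + free base ⇌ salt of the base, settled at all times (K = 630 L mol⁻¹)
    solid nucleophile ⇌ nucleophile, rate k4*(cs4 - [nucleophile]) while solid is left; crystals form when [nucleophile] > cs4 (solubility = 35.0 mM, k = 0.00397 s⁻¹)
    nucleophile + acid set free ⇌ idle adduct, settled at all times (K = 39.0 L mol⁻¹)
    acid set free + scavenger → scavenged by-product (k = 0.715 L mol⁻¹ s⁻¹)

At 2.50 min Saturday's keeps 55.8% of its solid nucleophile and Sunday's 67.9%, so 0.0177 M and 0.0177 M have dissolved, equal amounts from different charges, inside reaches of 8.91 min and 12.3 min. Saturday's flask read at 10.0 min, past its reach of 8.91 min, holds 0% of its solid and 53.8% target.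

(The earlier runs and the new flask come from a simulation with made-up constants.)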